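L runs behind D in the south-east run, 5% against 30% at 0.250 min, so I read the flask as X giving D, then D taking up Q to give L. Q was not read; I assume one Q per L.

| flask | X | Q | G | temperature | remark | time |
|---|---|---|---|---|---|---|
| south-east | 44 mM | 66 mM | 7.9 mM | 80 °C | run made earlier |  |
| beta | 44 mM | 44.0 mM | 7.9 mM | 80 °C |  | 10 min |
| zeta | 44 mM | 44.0 mM | 7.9 mM | 50 °C |  | 10 min |

south-east run (percent of the X charged)

| time / min | D / % | L / % |
|---|---|---|
| 0.250 | 30 | 5 |
| 0.417 | 37 | 11 |
| 0.667 | 41 | 25 |
| 1.00 | 41 | 38 |
| 2.00 | 25 | 53 |
| 3.00 | 16 | 62 |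

(each reading ± 2 percentage points)

* the best flask by amount of D, in percent of the X charged; "all alike" if 1.5 percentage points covers them all (beta / zeta / all alike)
* amount of D at the end, in percent of the X charged, beta
* amount of D at the end, in percent of the X charged, zeta

- the numbers in the tables scatter by 2 percentage points (one standard deviation)
- a reading or a percentage of L counts all its forms, free or not
- the earlier runs do not show what temperature does; that part of a forecast is a guess

In south-east, charged Q exceeds charged X by 22.0 mM. I call this the surplus S: on my assumption, [Q] − [D] − [X] stays at S throughout a run. In beta and zeta, S is 0 mM.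

I have two ways to D in beta. The first works in decades on D itself: south-east loses 0.194 of a decade between 2.00 min and 3.00 min, and that pace carried to 10 min leaves 0.704%. The second follows log10([Q]/[D]), with [Q] = [D] + S while D + L stands flat near 78.0%. It climbs at 0.138 min⁻¹, which gives a reading τ = 1.57 min for a flask of zero surplus, where D's share goes as τ/(τ + t). That makes 13.6% in beta.

They part, and the first cheats. Its pace belongs to [Q] near 29.0 mM, but at zero surplus, with X gone, [Q] equals [D], 7.04 mM at the same D, a smaller partner. I commit to the second. For zeta I have no rate, only the expectation that a slower flask lengthens τ and holds more D.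

The forecast names zeta, with 0.5% (0% to 3%) in beta and 28% (14% to 40%) in zeta, on the ground that “Q has run out, at about 2 Q per X”; I take one Q per L instead.

The flasks give 10.2% in beta and 40.8% in zeta, so zeta is best, and beta lies nearer my second way than my first.

    X + G → G + D (k = 32.0 M⁻¹ min⁻¹, Ea = 62.0 kJ mol⁻¹)
    Q + G + D → G + L (k = 540 M⁻² min⁻¹, Ea = 51.0 kJ mol⁻¹)
    L → Z (k = 0.0110 min⁻¹, Ea = 108 kJ mol⁻¹)
    J ⇌ L, rate k4*(cs4 - [L]) while solid is left; crystals form when [L] > cs4 (solubility = 11.0 mM, k = 7.60 min⁻¹)
    L → E (k = 4.80 × 10⁻⁴ min⁻¹, Ea = 99.0 kJ mol⁻¹)
    (constants at 50 °C)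

In beta, X reached half conversion at 0.386 min and was down to 0.0126% at 5.00 min; from then on D, 19.8% of the X charged, and Q, 19.8% of its own charge, fell together to 10.2% and 10.2% at 10.0 min. In zeta the step making D and the step using it both still ran at 10.0 min, with Q at 48.8% of its own charge, D at 40.8% and X at 7.98% of the X charged, and with S at zero Q equals the sum of the other two. Zeta's neighbour with X at 180 mM has S = −136 mM, with Q the limiting reagent. Counting Q as zero and X left as in zeta, S puts D at 67.6%; the computed flask holds 68.2%, with 2.43% of its Q left.

The earlier runs and the new flask stem from a simulated flask with made-up constants, noise included.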